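**Plan**

1. Retrosynthesis (lactone atoms O1, C2(=O), C3, C4, C5; Ca = carbinol carbon on C3; Cb = benzylic CH2 on C4): the O1–C2 ester bond is cut, C5 is raised to a carboxyl lactonised onto the Ca oxygen, and Cb is given a temporary oxygen lactonised onto C2. This uncovers a C2-symmetric, cis-fused bis-lactone (3,7-dioxabicyclo[3.3.0]octane-2,6-dione) that is not in the target.
2. Both benzylic C–O bonds are taken back to ketones and the C3–C4 bond is cut, leaving two molecules of one aroylacetate.
3. Forward: Claisen condensation; oxidative enolate dimerisation (C3–C4); double transfer hydrogenation with dynamic kinetic resolution (all stereocentres); closure of the two temporary lactone rings; reductive cleavage of one benzylic C–O (makes Cb H2, frees the C2 carboxyl); reduction of the second lactone (C5 to CH2OH, frees Ca–OH) and closure of the target ring O1–C2; debenzylation.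
4. Enabling feature: C3 and C4 each lie between an acyl-level carbon (C2, C5) and a benzylic carbon bearing the same 4-hydroxy-3-methoxyphenyl ring. With Ca and Cb both as ketones the skeleton is a homodimer whose C3 and C4 are enolisable 1,3-dicarbonyl methines, so a dl/meso mixture can converge.
5. Stereochemistry: the (S,S)-Ru catalyst sets Ca (S) and, through the dynamic resolution, C3 and C4 syn to their carbinols. The cis-fused bicycle becomes the trans-3,4-disubstituted lactone once the ring is re-formed through C2 and C5.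

Key step: step 3

Remark: the (S,S)-TsDPEN catalyst is assumed to give (S)-aryl carbinols as it does with acetophenone; if the sense is opposite, the (R,R)-catalyst is used.

**Route**

Step 1
Reactants: 1 methyl 4-(benzyloxy)-3-methoxybenzoate; 2 tert-butyl acetate
Product: 3 tert-butyl 3-[4-(benzyloxy)-3-methoxyphenyl]-3-oxopropanoate
Conditions: LiHMDS (2.5 equiv), THF, −78 → 0 °C; then cold 1 M HCl
Reagents that add atoms: tert-butyl acetate (compound 2), CC(=O)OC(C)(C)C
Why: Crossed Claisen condensation in which the lithium enolate of tert-butyl acetate, slow to self-condense, acylates the non-enolisable aryl ester and the product is held as its enolate by the excess base; no stereocentre is formed.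

Step 2
Reactants: 3 tert-butyl 3-[4-(benzyloxy)-3-methoxyphenyl]-3-oxopropanoate (2 equiv)
Product: 5 di-tert-butyl 2,3-bis[4-(benzyloxy)-3-methoxybenzoyl]butanedioate (dl/meso mixture), via α-iodo β-keto ester 4 (not isolated)
Conditions: NaH (1.05 equiv), THF, 0 °C; I2 (0.5 equiv), 0 °C → rt
Reagents that add atoms: none
Why: Oxidative dimerisation of a β-keto ester enolate (iodination of half of the sodium enolate, then SN2 displacement of iodide from 4 by the remaining enolate), the classical entry to 2,3-diacylsuccinates; both new stereocentres are 1,3-dicarbonyl methines and are deliberately left uncontrolled.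

Step 3
Reactants: 5 di-tert-butyl 2,3-bis[4-(benzyloxy)-3-methoxybenzoyl]butanedioate (dl/meso mixture)
Product: 7 di-tert-butyl (2S,3S)-2,3-bis{(S)-[4-(benzyloxy)-3-methoxyphenyl](hydroxy)methyl}butanedioate, via mono-reduced hydroxy ketone 6 (not isolated)
Conditions: RuCl[(S,S)-TsDPEN](p-cymene) (5 mol%), HCO2H/Et3N (5:2), DMF, 35 °C
Reagents that add atoms: none
Why: Noyori–Ikariya asymmetric transfer hydrogenation under dynamic kinetic resolution: the Ru–H/N–H catalyst delivers hydride and proton to each aryl ketone through the outer-sphere six-membered transition state while the formate/amine medium keeps the two methines, each flanked by a ketone and an ester carbonyl, epimerising through their enols. The closest known reaction type is the syn-selective transfer hydrogenation with dynamic kinetic resolution of α-alkyl β-aryl β-keto esters and amides. No ring is closed in this step, and the tert-butyl esters are chosen so that the γ-hydroxy esters should not lactonise before the second ketone is reduced. Both carbinol centres should be set (S) by the catalyst (aryl CH–π preference, acetophenone model), and each adjacent methine should be set syn to its carbinol because the epimer that places the bulky succinate branch anti to the incoming hydride reacts faster (Felkin-type). The step needs the same enantioface sense and the same syn selection at both ends, which gives the C2-symmetric (S,S,S,S) diol; the two identical aroylacetate halves and the two enolisable stereocentres of the substrate secure this, so that dl- and meso-5 converge. After the first reduction the reduced half is no longer a 1,3-dicarbonyl and stays fixed, so only the second half remains dynamic.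

Step 4
Reactants: 7 di-tert-butyl (2S,3S)-2,3-bis{(S)-[4-(benzyloxy)-3-methoxyphenyl](hydroxy)methyl}butanedioate
Product: 9 (3S,3aS,6S,6aS)-3,6-bis[4-(benzyloxy)-3-methoxyphenyl]tetrahydro-1H,3H-furo[3,4-c]furan-1,4-dione, via monolactone tert-butyl ester 8 (not isolated)
Conditions: TFA/CH2Cl2 (1:4), 0 °C → rt
Reagents that add atoms: none
Why: Acid-promoted loss of the tert-butyl groups with γ-lactonisation of each benzylic hydroxyl onto the remote carboxyl (5-exo-trig acyl substitution, retention at the carbinol carbons); only diols whose two methines have the same configuration can close both rings, and the cis-fused bicycle with both aryl groups on the convex face is also the thermodynamic arrangement should a benzylic C–O ionise reversibly.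

Step 5
Reactants: 9 (3S,3aS,6S,6aS)-3,6-bis[4-(benzyloxy)-3-methoxyphenyl]tetrahydro-1H,3H-furo[3,4-c]furan-1,4-dione
Product: 10 (2S,3S,4R)-4-[4-(benzyloxy)-3-methoxybenzyl]-2-[4-(benzyloxy)-3-methoxyphenyl]-5-oxooxolane-3-carboxylic acid
Conditions: Et3SiH (1.1 equiv), TFA/CH2Cl2 (1:1), 0 °C, stopped when the silane is consumed
Reagents that add atoms: none
Why: Ionic hydrogenation of a p-alkoxybenzylic ester: TFA ionises one lactone C–O (the chemistry of PMB ester cleavage) and Et3SiH reduces the cation to CH2; the two lactones are homotopic so either cleavage gives the same acid, release of bicyclic strain and the limiting silane should favour single cleavage, and the three remaining stereocentres are not touched.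

Step 6
Reactants: 10 (2S,3S,4R)-4-[4-(benzyloxy)-3-methoxybenzyl]-2-[4-(benzyloxy)-3-methoxyphenyl]-5-oxooxolane-3-carboxylic acid
Product: 12 (3S,4R)-4-[4-(benzyloxy)-3-methoxybenzyl]-3-{(S)-[4-(benzyloxy)-3-methoxyphenyl](hydroxy)methyl}oxolan-2-one, via seco hydroxy acid 11 (not isolated)
Conditions: NaH (1.0 equiv), THF, 0 °C; LiBH4 (3 equiv), THF, 0 °C → rt; then 1 M HCl to pH 3, EtOAc, rt
Reagents that add atoms: none
Why: Borohydride reduction of a lactone beside a carboxylate salt that LiBH4 does not touch (as in the reduction of succinic half-ester salts), then spontaneous γ-lactonisation of the primary alcohol onto the freed carboxyl (5-exo-trig) in preference to a β-lactone with the benzylic hydroxyl; the C–O bond at Ca is never broken, so its (S) configuration is carried over, and C3/C4 emerge trans because the new ring uses the former exocyclic carboxyl.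

Step 7
Reactants: 12 (3S,4R)-4-[4-(benzyloxy)-3-methoxybenzyl]-3-{(S)-[4-(benzyloxy)-3-methoxyphenyl](hydroxy)methyl}oxolan-2-one
Product: 13 (3S,4R)-3-[(S)-hydroxy(4-hydroxy-3-methoxyphenyl)methyl]-4-(4-hydroxy-3-methoxybenzyl)oxolan-2-one
Conditions: H2 (1 atm), 10% Pd/C, EtOAc, rt, stopped at complete debenzylation
Reagents that add atoms: none
Why: Hydrogenolysis of aryl benzyl ethers over Pd/C, which under neutral conditions at 1 atm should be much faster than loss of a free secondary benzylic hydroxyl; the lactone C–O of the target is not benzylic.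

**Compound list**

1 | methyl 4-(benzyloxy)-3-methoxybenzoate | COC(=O)c1ccc(OCc2ccccc2)c(OC)c1 | starting material
2 | tert-butyl acetate | CC(=O)OC(C)(C)C | starting material
3 | tert-butyl 3-[4-(benzyloxy)-3-methoxyphenyl]-3-oxopropanoate | CC(C)(C)OC(=O)CC(=O)c1ccc(OCc2ccccc2)c(OC)c1 | intermediate
4 | tert-butyl 3-[4-(benzyloxy)-3-methoxyphenyl]-2-iodo-3-oxopropanoate (racemic) | CC(C)(C)OC(=O)C(I)C(=O)c1ccc(OCc2ccccc2)c(OC)c1 | intermediate (not isolated)
5 | di-tert-butyl 2,3-bis[4-(benzyloxy)-3-methoxybenzoyl]butanedioate (dl/meso mixture) | CC(C)(C)OC(=O)C(C(=O)c1ccc(OCc2ccccc2)c(OC)c1)C(C(=O)c1ccc(OCc2ccccc2)c(OC)c1)C(=O)OC(C)(C)C | intermediate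
6 | di-tert-butyl (2S)-3-[4-(benzyloxy)-3-methoxybenzoyl]-2-{(S)-[4-(benzyloxy)-3-methoxyphenyl](hydroxy)methyl}butanedioate (C3 epimers interconverting) | CC(C)(C)OC(=O)[C@H]([C@H](O)c1ccc(OCc2ccccc2)c(OC)c1)C(C(=O)c1ccc(OCc2ccccc2)c(OC)c1)C(=O)OC(C)(C)C | intermediate (not isolated)
7 | di-tert-butyl (2S,3S)-2,3-bis{(S)-[4-(benzyloxy)-3-methoxyphenyl](hydroxy)methyl}butanedioate | CC(C)(C)OC(=O)[C@H]([C@H](O)c1ccc(OCc2ccccc2)c(OC)c1)[C@@H]([C@H](O)c1ccc(OCc2ccccc2)c(OC)c1)C(=O)OC(C)(C)C | intermediate
8 | tert-butyl (2S,3S,4S)-2-[4-(benzyloxy)-3-methoxyphenyl]-4-{(S)-[4-(benzyloxy)-3-methoxyphenyl](hydroxy)methyl}-5-oxooxolane-3-carboxylate | CC(C)(C)OC(=O)[C@@H]1[C@@H](c2ccc(OCc3ccccc3)c(OC)c2)OC(=O)[C@@H]1[C@H](O)c1ccc(OCc2ccccc2)c(OC)c1 | intermediate (not isolated)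
9 | (3S,3aS,6S,6aS)-3,6-bis[4-(benzyloxy)-3-methoxyphenyl]tetrahydro-1H,3H-furo[3,4-c]furan-1,4-dione | O=C1O[C@H](c2ccc(OCc3ccccc3)c(OC)c2)[C@H]2C(=O)O[C@H](c3ccc(OCc4ccccc4)c(OC)c3)[C@@H]12 | intermediate
10 | (2S,3S,4R)-4-[4-(benzyloxy)-3-methoxybenzyl]-2-[4-(benzyloxy)-3-methoxyphenyl]-5-oxooxolane-3-carboxylic acid | O=C1O[C@H](c2ccc(OCc3ccccc3)c(OC)c2)[C@@H](C(=O)O)[C@H]1Cc1ccc(OCc2ccccc2)c(OC)c1 | intermediate
11 | (2S,3R)-3-[4-(benzyloxy)-3-methoxybenzyl]-2-{(S)-[4-(benzyloxy)-3-methoxyphenyl](hydroxy)methyl}-4-hydroxybutanoic acid | OC[C@H](Cc1ccc(OCc2ccccc2)c(OC)c1)[C@H](C(=O)O)[C@H](O)c1ccc(OCc2ccccc2)c(OC)c1 | intermediate (not isolated)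
12 | (3S,4R)-4-[4-(benzyloxy)-3-methoxybenzyl]-3-{(S)-[4-(benzyloxy)-3-methoxyphenyl](hydroxy)methyl}oxolan-2-one | COc1cc(C[C@H]2COC(=O)[C@@H]2[C@H](O)c2ccc(OCc3ccccc3)c(OC)c2)ccc1OCc1ccccc1 | intermediate
13 | (3S,4R)-3-[(S)-hydroxy(4-hydroxy-3-methoxyphenyl)methyl]-4-(4-hydroxy-3-methoxybenzyl)oxolan-2-one | COc1cc(C[C@H]2COC(=O)[C@@H]2[C@H](O)c2ccc(O)c(OC)c2)ccc1O | target

**Step count and risks**

Total steps: 7. Longest linear sequence: 7 (from compound 1).

Steps most likely to fail:

1. Step 3. The second reduction may lose diastereocontrol (mismatch between the catalyst and the stereodiad formed first), the hindered methine may epimerise too slowly for the dynamic resolution, or a γ-hydroxy ester may lactonise early and move the second reduction into a cyclic manifold. Fallback, setting out from 5 and coming back at 10: compound 5 is reduced under substrate control with Zn(BH4)2 (Et2O, 0 °C), where the zinc chelate of each β-keto ester unit takes hydride anti to the branch; the dl part of 5 should give the racemic syn,syn-diol F1. TFA/CH2Cl2 as in step 4 closes it to the racemic bis-lactone F2; material from meso-5 cannot close the second ring and is removed by base extraction. Et3SiH/TFA as in step 5 gives the racemic acid-lactone F3. This is resolved by fractional crystallisation of the 1-phenylethylammonium salt F4 (whichever amine enantiomer gives the less soluble salt with 10 is taken), and acidification of F4 returns 10.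

2. Step 5. The second lactone may ionise and take up hydride before the first is consumed, giving the dibenzylsuccinic acid, or the benzylic cation may eliminate. Fallback, setting out from 9 and coming back at 10: the bis-lactone is opened by SN2 attack of benzeneselenolate (PhSeSePh, NaBH4, DMF/EtOH, 60 °C, 1.05 equiv) at one benzylic carbon with inversion; the carboxylate that forms should disfavour a second anionic attack. Acidification gives the selenide acid-lactone F5, and radical reduction (Bu3SnH, AIBN, toluene, 80 °C) replaces selenium by hydrogen to return 10.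

3. Step 7. The benzylic Ca–OH may be hydrogenolysed along with or after debenzylation. Fallback, setting out from 9 and coming back at 13: hydrogenation of 9 over Pd/C (EtOAc/AcOH, 1 atm) removes both benzyl ethers and, continued to the uptake of a third equivalent, cleaves one lactone C–O to give the phenolic acid-lactone F6. TBSCl/imidazole (DMF) silylates both phenols and the carboxyl to the tris-silyl compound F7, whose silyl ester is lost on aqueous work-up to leave the bis-silyl ether acid F8. Reduction and relactonisation as in step 6 lead through the seco acid F9 to the bis-silyl ether of the target F10. Buffered fluoride (TBAF/AcOH, THF, 0 °C) frees both phenols and gives 13, so no hydrogenolysis is run while Ca–OH is free.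

**Further compounds**

F1 | step 3 | racemic di-tert-butyl (2S*,3S*)-2,3-bis{(S*)-[4-(benzyloxy)-3-methoxyphenyl](hydroxy)methyl}butanedioate | CC(C)(C)OC(=O)[C@H]([C@H](O)c1ccc(OCc2ccccc2)c(OC)c1)[C@@H]([C@H](O)c1ccc(OCc2ccccc2)c(OC)c1)C(=O)OC(C)(C)C.CC(C)(C)OC(=O)[C@@H]([C@@H](O)c1ccc(OCc2ccccc2)c(OC)c1)[C@H]([C@@H](O)c1ccc(OCc2ccccc2)c(OC)c1)C(=O)OC(C)(C)C
F2 | step 3 | racemic (3S*,3aS*,6S*,6aS*)-3,6-bis[4-(benzyloxy)-3-methoxyphenyl]tetrahydro-1H,3H-furo[3,4-c]furan-1,4-dione | O=C1O[C@H](c2ccc(OCc3ccccc3)c(OC)c2)[C@H]2C(=O)O[C@H](c3ccc(OCc4ccccc4)c(OC)c3)[C@@H]12.O=C1O[C@@H](c2ccc(OCc3ccccc3)c(OC)c2)[C@@H]2C(=O)O[C@@H](c3ccc(OCc4ccccc4)c(OC)c3)[C@H]12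
F3 | step 3 | racemic (2S*,3S*,4R*)-4-[4-(benzyloxy)-3-methoxybenzyl]-2-[4-(benzyloxy)-3-methoxyphenyl]-5-oxooxolane-3-carboxylic acid | O=C1O[C@H](c2ccc(OCc3ccccc3)c(OC)c2)[C@@H](C(=O)O)[C@H]1Cc1ccc(OCc2ccccc2)c(OC)c1.O=C1O[C@@H](c2ccc(OCc3ccccc3)c(OC)c2)[C@H](C(=O)O)[C@@H]1Cc1ccc(OCc2ccccc2)c(OC)c1
F4 | step 3 | 1-phenylethylammonium (2S,3S,4R)-4-[4-(benzyloxy)-3-methoxybenzyl]-2-[4-(benzyloxy)-3-methoxyphenyl]-5-oxooxolane-3-carboxylate (one enantiomer of the amine; the SMILES omits its configuration) | O=C1O[C@H](c2ccc(OCc3ccccc3)c(OC)c2)[C@@H](C(=O)[O-])[C@H]1Cc1ccc(OCc2ccccc2)c(OC)c1.CC([NH3+])c1ccccc1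
F5 | step 5 | (2S,3S,4R)-2-[4-(benzyloxy)-3-methoxyphenyl]-4-{(R)-[4-(benzyloxy)-3-methoxyphenyl](phenylselanyl)methyl}-5-oxooxolane-3-carboxylic acid | O=C1O[C@H](c2ccc(OCc3ccccc3)c(OC)c2)[C@@H](C(=O)O)[C@H]1[C@@H]([Se]c1ccccc1)c1ccc(OCc2ccccc2)c(OC)c1
F6 | step 7 | (2S,3S,4R)-4-(4-hydroxy-3-methoxybenzyl)-2-(4-hydroxy-3-methoxyphenyl)-5-oxooxolane-3-carboxylic acid | O=C1O[C@H](c2ccc(O)c(OC)c2)[C@@H](C(=O)O)[C@H]1Cc1ccc(O)c(OC)c1
F7 | step 7 | tert-butyldimethylsilyl (2S,3S,4R)-4-[4-(tert-butyldimethylsilyloxy)-3-methoxybenzyl]-2-[4-(tert-butyldimethylsilyloxy)-3-methoxyphenyl]-5-oxooxolane-3-carboxylate | O=C1O[C@H](c2ccc(O[Si](C)(C)C(C)(C)C)c(OC)c2)[C@@H](C(=O)O[Si](C)(C)C(C)(C)C)[C@H]1Cc1ccc(O[Si](C)(C)C(C)(C)C)c(OC)c1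
F8 | step 7 | (2S,3S,4R)-4-[4-(tert-butyldimethylsilyloxy)-3-methoxybenzyl]-2-[4-(tert-butyldimethylsilyloxy)-3-methoxyphenyl]-5-oxooxolane-3-carboxylic acid | O=C1O[C@H](c2ccc(O[Si](C)(C)C(C)(C)C)c(OC)c2)[C@@H](C(=O)O)[C@H]1Cc1ccc(O[Si](C)(C)C(C)(C)C)c(OC)c1
F9 | step 7 | (2S,3R)-3-[4-(tert-butyldimethylsilyloxy)-3-methoxybenzyl]-2-{(S)-[4-(tert-butyldimethylsilyloxy)-3-methoxyphenyl](hydroxy)methyl}-4-hydroxybutanoic acid | OC[C@H](Cc1ccc(O[Si](C)(C)C(C)(C)C)c(OC)c1)[C@H](C(=O)O)[C@H](O)c1ccc(O[Si](C)(C)C(C)(C)C)c(OC)c1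
F10 | step 7 | (3S,4R)-4-[4-(tert-butyldimethylsilyloxy)-3-methoxybenzyl]-3-{(S)-[4-(tert-butyldimethylsilyloxy)-3-methoxyphenyl](hydroxy)methyl}oxolan-2-one | COc1cc(C[C@H]2COC(=O)[C@@H]2[C@H](O)c2ccc(O[Si](C)(C)C(C)(C)C)c(OC)c2)ccc1O[Si](C)(C)C(C)(C)C
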